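**Retrosynthetic overview**
1. Target ⇐ its C3 ketone, by hydride reduction from the face opposite the angular methyl group.
2. C3 ketone ⇐ eleven-membered-ring ketone. The ketone is turned into an enolonium (α-keto cation) equivalent at C4, which the C10=C1 alkene attacks across the ring. This key C4–C10 bond joins a ketone α-carbon and an alkene carbon, both normally nucleophilic.
3. Macrocyclic ketone ⇐ hyperjapone A, by epoxidation, reductive epoxide opening and oxidation.
4. Hyperjapone A ⇐ α-humulene + the methylene trione from norflavesone (hetero-Diels–Alder), then resolution; norflavesone ⇐ isobutyrylphloroglucinol + MeI.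
5. Ring order: dienone ring (dearomatisation) → dihydropyran (cycloaddition) → cycloheptane, then cyclopentane (both in the key step, by 1,2-shift and proton loss).

Assumption: the racemic cycloadduct is drawn as the enantiomer that is carried on.
Labels (from the target): C1 = CH bearing isopropenyl; C2 = CH2; C3 = carbinol carbon; C4 = methyl-bearing quaternary carbon; C5, C6 = CH2; C7 = CH joined to C11; C8 = methyl-bearing C–O carbon; C9 = CH2; C10 = ring-fusion CH; C11 = CH2 between C7 and the dienone ring; C12–C17 = dienone ring (C13 bears the pyran oxygen, C14 the gem-dimethyl group, C16 the isobutyryl group, C17 the enol OH). In the eleven-membered-ring intermediates the C(CH3)2 carbon lies between C2 and C1.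

**Step 1**
Reactants: 1 2-methyl-1-(2,4,6-trihydroxyphenyl)propan-1-one
Product: 2 norflavesone
Conditions: MeI (3.0 equiv), NaOMe (3.1 equiv), MeOH, 0 °C to rt
Reagents that add atoms: iodomethane, CI
Why: Dearomatising C-methylation of the phloroglucinol polyanion puts two methyl groups on one ring carbon and one on a second (over- and under-methylated material is removed by chromatography), and no stereocentre is formed.

**Step 2**
Reactants: 2 norflavesone; 3 α-humulene
Product: 5 rac-hyperjapone A, via methylene trione 4 (not isolated)
Conditions: TEMPO (1.1 equiv), Ag2O (1.5 equiv), 3 (3 equiv), toluene, rt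
Reagents that add atoms: none
Why: Ag2O/TEMPO dehydrogenates the methyl-bearing enol to the 2-methylene trione 4, whose inverse-electron-demand hetero-Diels–Alder reaction with the most reactive (E)-trisubstituted alkene of 3 is suprafacial with oxygen going to the methyl-bearing carbon, so C7–H and C8–CH3 end up anti (trans-fused dihydropyran) in racemic form.

**Step 3**
Reactants: 5 rac-hyperjapone A
Product: 6 (7S,8R)-hyperjapone A
Conditions: preparative HPLC on amylose tris(3,5-dimethylphenylcarbamate), hexane/i-PrOH/TFA 95:5:0.1, rt
Reagents that add atoms: none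
Why: Chromatographic resolution on a chiral stationary phase separates the enantiomers of the acidic enol (TFA suppresses ionisation), the (7S,8R) antipode is identified by comparing measured and calculated circular dichroism spectra, and this fixes the absolute configuration of C7 and C8 for the rest of the route.

**Step 4**
Reactants: 6 (7S,8R)-hyperjapone A
Product: 7 (3R,4R)-epoxide of 6
Conditions: mCPBA (1.05 equiv), NaHCO3, CH2Cl2, 0 °C
Reagents that add atoms: 3-chloroperoxybenzoic acid, O=C(OO)c1cccc(Cl)c1
Why: Prilezhaev epoxidation selects the electron-rich trisubstituted C3=C4 alkene over the neopentylic disubstituted alkene and the hydrogen-bonded enol, and the peracid approaches the outward-facing side of the alkene in the macrocycle to give the trans (3R,4R)-epoxide.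

**Step 5**
Reactants: 7 (3R,4R)-epoxide of 6
Product: 8 (3R,4S)-alcohol
Conditions: Cp2TiCl2 (20 mol %), Mn dust (2 equiv), 2,4,6-collidine·HCl (2.5 equiv), 1,4-cyclohexadiene (10 equiv), THF, rt
Reagents that add atoms: none
Why: In this radical reductive epoxide opening (Nugent–RajanBabu reaction, catalytic Gansäuer variant) Cp2TiCl (trivalent titanium) cleaves the C4–O bond to the tertiary radical, 1,4-cyclohexadiene delivers hydrogen to C4 from the open outer face and the C3–O bond is untouched, giving the anti-Markovnikov (3R)-alcohol; the C4 configuration does not matter because C4 becomes sp2 again in step 7.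

**Step 6**
Reactants: 8 (3R,4S)-alcohol
Product: 9 macrocyclic C3 ketone
Conditions: NPr4RuO4 (5 mol %), NMO (1.5 equiv), 4 Å MS, CH2Cl2, rt
Reagents that add atoms: none
Why: Ley–Griffith oxidation converts the hindered secondary alcohol into the ketone under neutral conditions that leave both alkenes, the enol ether and the tricarbonyl enol untouched, and no new stereocentre is formed.

**Step 7**
Reactants: 9 macrocyclic C3 ketone
Product: 13 C3 ketone of the target, via bis-silyl enol ether 10 (not isolated), via iodanyl enolate 11 (not isolated), via silyl ether 12 (not isolated)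
Conditions: TMSOTf (2.4 equiv), Et3N (3.0 equiv), CH2Cl2, 0 °C to rt; evaporate, pentane, filter; PhI(OH)OTs (1.2 equiv), BF3·OEt2 (1.5 equiv), CH2Cl2, −78 to −20 °C; aq. NaHCO3
Reagents that add atoms: none
Why: Proposed new method: soft enolisation silylates the acidic enol and converts the ketone into the more substituted C3=C4 silyl enol ether 10 (C2 is neopentylic and the tetrasubstituted enol ether is the thermodynamic one); ligand exchange on BF3-activated PhI(OH)OTs gives the O-bound aryl-λ3-iodanyl enolate 11 (trivalent iodine), an enolonium species in which C4 is an α-keto cation equivalent; the C10=C1 alkene lying across the eleven-membered ring attacks C4 from inside the ring as iodobenzene leaves (C4–C10 bond, seven-membered ring, C4–CH3 and C10–H anti), the secondary C1 cation is relieved by 1,2-shift of C2 from the gem-dimethyl carbon to C1 (cyclopentanone, side chain cis to C10–H) and loss of a methyl proton gives the isopropenyl group; the closest known reactions are the intermolecular C–C coupling of such enolonium species with allylsilanes, silyl enol ethers and arenes and the oxidative cyclisation of unsaturated silyl enol ethers, and the ring-forming sequence is the one humulene-type epoxides follow under acid.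

**Step 8**
Reactants: 13 C3 ketone of the target
Product: 14 target compound
Conditions: NaBH4 (2 equiv), MeOH, −20 °C; aq. NH4Cl
Reagents that add atoms: none
Why: Borohydride reduction of the cyclopentanone occurs from the face opposite the adjacent angular C4 methyl group (as in 17-oxo steroid reductions), giving the (3R)-alcohol cis to that methyl group, while the β-tricarbonyl unit is protected from hydride as its enolate.

**Compound list**
1 | 2-methyl-1-(2,4,6-trihydroxyphenyl)propan-1-one (isobutyrylphloroglucinol) | CC(C)C(=O)c1c(O)cc(O)cc1O | starting material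
2 | norflavesone: 2-isobutyryl-4,6,6-trimethylcyclohexane-1,3,5-trione, drawn as its dienol | CC(C)C(=O)C1=C(O)C(C)=C(O)C(C)(C)C1=O | intermediate
3 | α-humulene: (1E,4E,8E)-2,6,6,9-tetramethylcycloundeca-1,4,8-triene | C/C1=C\CC(C)(C)/C=C/C/C(C)=C/CC1 | starting material
4 | methylene trione: 2-isobutyryl-6,6-dimethyl-4-methylidenecyclohexane-1,3,5-trione (enol form) | C=C1C(=O)C(C)(C)C(=O)C(C(=O)C(C)C)=C1O | intermediate
5 | rac-(7S,8R)-hyperjapone A: trans-fused dihydropyran on the eleven-membered ring, both ring alkenes E, racemate | C/C1=C\CC(C)(C)/C=C/C[C@@]2(C)OC3=C(C[C@@H]2CC1)C(O)=C(C(=O)C(C)C)C(=O)C3(C)C | intermediate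
6 | (7S,8R)-hyperjapone A, single enantiomer | C/C1=C\CC(C)(C)/C=C/C[C@@]2(C)OC3=C(C[C@@H]2CC1)C(O)=C(C(=O)C(C)C)C(=O)C3(C)C | intermediate
7 | (3R,4R,7S,8R)-3,4-epoxide of 6 (trans epoxide, oxygen on the outer face) | C[C@@]14O[C@@H]4CC(C)(C)/C=C/C[C@@]2(C)OC3=C(C[C@@H]2CC1)C(O)=C(C(=O)C(C)C)C(=O)C3(C)C | intermediate
8 | (3R,4S,7S,8R)-3-hydroxy-3,4-dihydro derivative of 6 (secondary alcohol at C3, H at C4) | C[C@@H]1[C@H](O)CC(C)(C)/C=C/C[C@@]2(C)OC3=C(C[C@@H]2CC1)C(O)=C(C(=O)C(C)C)C(=O)C3(C)C | intermediate
9 | (4S,7S,8R)-3-oxo-3,4-dihydro derivative of 6 (eleven-membered-ring ketone, C4 epimerisable) | C[C@@H]1C(=O)CC(C)(C)/C=C/C[C@@]2(C)OC3=C(C[C@@H]2CC1)C(O)=C(C(=O)C(C)C)C(=O)C3(C)C | intermediate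
10 | bis(trimethylsilyl) derivative of 9: (3Z)-C3=C4 silyl enol ether (ring bonds trans across C3=C4) and C17–OSiMe3 | C/C1=C(O[Si](C)(C)C)\CC(C)(C)/C=C/C[C@@]2(C)OC3=C(C[C@@H]2CC1)C(O[Si](C)(C)C)=C(C(=O)C(C)C)C(=O)C3(C)C | intermediate
11 | enolonium species: C3–O–I(Ph)(OTs) enolate of 9, C17–OSiMe3 retained | C/C1=C(OI(c4ccccc4)OS(=O)(=O)c4ccc(C)cc4)\CC(C)(C)/C=C/C[C@@]2(C)OC3=C(C[C@@H]2CC1)C(O[Si](C)(C)C)=C(C(=O)C(C)C)C(=O)C3(C)C | intermediate
12 | C17-O-trimethylsilyl ether of 13 | C=C(C)[C@@H]1CC(=O)[C@]2(C)CC[C@H]3CC4=C(O[C@]3(C)C[C@@H]12)C(C)(C)C(=O)C(C(=O)C(C)C)=C4O[Si](C)(C)C | intermediate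
13 | (1R,4R,7S,8R,10S)-3-oxo analogue of the target (cyclopentanone in place of the C3 carbinol) | C=C(C)[C@@H]1CC(=O)[C@]2(C)CC[C@H]3CC4=C(O[C@]3(C)C[C@@H]12)C(C)(C)C(=O)C(C(=O)C(C)C)=C4O | intermediate
14 | CNP0510355.1, (1R,3R,4R,7S,8R,10S) in the labels above | C=C(C)[C@@H]1C[C@@H](O)[C@]2(C)CC[C@H]3CC4=C(O[C@]3(C)C[C@@H]12)C(C)(C)C(=O)C(C(=O)C(C)C)=C4O | target

**Step count**
Total steps: 8. Longest linear sequence: 8 steps (1 to 14); α-humulene 3 enters at step 2.

**Steps most likely to fail**

Step 7 is the least precedented.
- Silylation may also touch the isobutyryl group.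
- The enolonium may give only the α-tosyloxy ketone or the enone.
- The C1 cation may choose a hydride or methyl shift, because the migrating C2 is now α to a carbonyl group.
- The face of C4 that is attacked is controlled only by the ring conformation.

Fallback: set out from epoxide 7 and treat it with TsOH·H2O in CH2Cl2 at 0 °C. Protonation opens the epoxide at C4 to the tertiary cation at the alcohol oxidation level, the C10=C1 alkene attacks anti to the departing oxygen, and the same 1,2-shift and proton loss give the target directly. This fallback comes back to the route at 14 and makes no new compound (F0).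

Step 5 can fail because the tertiary C4 radical may add across the ring to the C10=C1 alkene before it is reduced, and the acidic enol can bind titanium. Fallback: set out from 7 and isomerise the epoxide with Et2Al(TMP) (diethylaluminium 2,2,6,6-tetramethylpiperidide, 3 equiv, toluene, 0 °C; syn-elimination through the C4 methyl group) to the exocyclic allylic alcohol F1. Redox isomerisation of F1 with [Ir(cod)(PCy3)(py)]PF6 (activated with H2, THF, rt) then gives the ketone, so the route is rejoined at 9.

Step 8 can fail in facial selectivity, because the isopropenyl group on C1 sits on the face from which hydride must come. Fallback: set out from 13 and accept hydride delivery from the methyl side, which gives the (3S)-alcohol F2. Mitsunobu reaction of F2 (PPh3, DIAD, 4-nitrobenzoic acid, toluene, rt) inverts C3 to give the (3R)-4-nitrobenzoate F3, and LiOH in THF/H2O cleaves the ester, which comes back to the route at 14.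

**Further compounds**
F0 | step 7 | none | none
F1 | step 5 | (3R,7S,8R)-allylic alcohol: C3–OH with exocyclic methylidene at C4, otherwise as 8 | C=C1[C@H](O)CC(C)(C)/C=C/C[C@@]2(C)OC3=C(C[C@@H]2CC1)C(O)=C(C(=O)C(C)C)C(=O)C3(C)C
F2 | step 8 | (3S)-epimer of 14 | C=C(C)[C@@H]1C[C@H](O)[C@]2(C)CC[C@H]3CC4=C(O[C@]3(C)C[C@@H]12)C(C)(C)C(=O)C(C(=O)C(C)C)=C4O
F3 | step 8 | (3R)-4-nitrobenzoate of 14 | C=C(C)[C@@H]1C[C@@H](OC(=O)c5ccc(cc5)[N+](=O)[O-])[C@]2(C)CC[C@H]3CC4=C(O[C@]3(C)C[C@@H]12)C(C)(C)C(=O)C(C(=O)C(C)C)=C4O
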